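Readings and results come from a simulation for an exercise, noise included.

Follow the first product out.

the same everywhere: substrate 10 mM
- theta: reagent 6 mM; run made earlier
- zeta: reagent 62 mM; run made earlier
- larch: reagent 5.00 mM; time 15 min
- birch: reagent 30.0 mM; time 15 min
- elm: reagent 40.0 mM; time 15 min

| run | time / min | tetra adduct / % | first product / % | substrate / % |
|---|---|---|---|---|
| theta | 1.33 | 0 | 7.5 | 92.4 |
| theta | 2.50 | 0.1 | 13.3 | 87.5 |
| theta | 4.00 | 0 | 19.3 | 80.8 |
| theta | 8.00 | 0.3 | 29.6 | 70.3 |
| theta | 15.0 | 0 | 40.2 | 59.0 |
| zeta | 1.33 | 0.2 | 54.6 | 43.5 |
| zeta | 4.00 | 0.7 | 82.7 | 9.7 |
| zeta | 8.00 | 5.6 | 82.4 | 0.7 |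
| zeta | 10.0 | 8.7 | 78.9 | 0.5 |
| zeta | 15.0 | 16.7 | 69.7 | 0.2 |

(standard deviation of a reading: 0.3 percentage points)

- which of these holds the largest part of the substrate at the end of larch (first product / substrate / triple product / tetra adduct / bis adduct)
- which of these holds the largest part of the substrate at the end of birch (first product / substrate / triple product / tetra adduct / bis adduct)
- which of these holds the largest part of the substrate at the end of elm (first product / substrate / triple product / tetra adduct / bis adduct)
- tetra adduct at the end of birch, in percent of the substrate charged

- the analysis behind the earlier runs scatters by 0.3 percentage points, standard deviation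
- a reading or a percentage of first product counts all its forms, free or not

In zeta, with substrate down to 0.7% at 8.00 min, first product falls along a nearly straight line: 0.0175 min⁻¹ of the charge, then 0.0184 min⁻¹, though reagent is being used up. A first-order decay slackens as it goes, and these readings do not. So the reckoning here treats the level of first product that reagent meets as fixed, with the outflow following c(reagent). The carried quantity is the exit coefficient: the share of the charge leaving first product per minute per mM of reagent. Taking one reagent per first product and 3 more per tetra adduct:

c(reagent), zeta ≈ 48.2 mM

exit coefficient = 3.82 × 10⁻⁴ mM⁻¹ min⁻¹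

Now the question turned round. In larch, first product could pass substrate only by taking over half of it, but reagent is charged at half the substrate. As the limiting reagent it allows a tie at best, so first product does not pass substrate. In birch, first product keeps the largest part as long as substrate left and exit together stay under half the charge. With about 20.0 mM of reagent after the first step, zeta's substrate decay scales to:

time constant of substrate, birch ≈ 4.63 min

substrate left, birch ≈ 3.91%

exit, birch ≈ 11.5%

Together they come to 15.4%, well below that mark. Zeta's hidden adducts over its tetra rate, scaled to birch's reagent, give a first-order lag: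

lag, birch ≈ 20.2 min

tetra adduct, birch ≈ 3.37%

The forecast says substrate for larch, first product for birch, first product for elm, and 2.5% of tetra adduct in birch, lower than this reckoning: “Holdup is about 15 min, so tetra adduct is about 2.5%.”

The flasks give substrate for larch, first product for birch, first product for elm, and 3.00% of tetra adduct in birch.

    reagent + bis adduct → triple product (k = 0.244 M⁻¹ s⁻¹)
    crystals ⇌ first product, rate k2*(cs2 - [first product]) while solid is left; crystals form when [first product] > cs2 (solubility = 6.90 mM, k = 0.136 s⁻¹)
    reagent + first product → bis adduct (k = 0.0104 M⁻¹ s⁻¹)
    substrate + reagent → first product (k = 0.175 M⁻¹ s⁻¹)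
    reagent + triple product → tetra adduct (k = 0.0635 M⁻¹ s⁻¹)

In birch, crystals, counted in first product, stood at 9.75% after 7.50 min and 15.7% after 15.0 min, the dissolved rest of first product stood at 69.0% of the charge, and the adducts beyond it held 11.9% against the 11.5% reckoned. In elm, where the coefficient at 30.0 mM gives 17.2%, crystals stood at 12.8% after 15.0 min, and the adducts beyond first product held 17.5%.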